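**Retrosynthetic overview**
- The target, robinetinidol-(4α→8)-epigallocatechin, comes from its deca-O-benzyl ether; all phenols are unmasked last by hydrogenolysis.
- The upper C3–OH and C4–H come from hydroboration–oxidation of a 4-aryl-2H-chromene (flav-3-ene) anti to the C2 aryl, which gives the 2,3-trans-3,4-trans array.
- Ring C (O1–C2 bond) comes from an oxa-6π electrocyclisation of a vinyl o-quinone methide that already carries the lower flavan on its methide carbon.
- The o-quinone methide comes from 8-lithiated hexa-O-benzyl-epigallocatechin plus a 2'-O-Boc chalcone (this addition makes the C4–C8 interflavan bond); the chalcone comes from an acetophenone and an aldehyde.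
- Ring order: rings A, B and the whole lower unit (rings D, E, F) are bought and ring C is the only ring built. (−)-Epigallocatechin is the only source of chirality: the upper C2 is fixed by separating the two ring-closure diastereomers, and C3 and C4 follow from C2.

Assumption: the SMILES is read as robinetinidol-(4α→8)-epigallocatechin (upper unit 2R,3S,4S, i.e. 2,3-trans-3,4-trans; lower unit 2R,3R); (−)-epigallocatechin, acetophenone 4 and aldehyde 5 are taken as purchasable.

Abbreviations: Bn = benzyl; Boc = tert-butoxycarbonyl; "B-ring aryl" = 3,4,5-tris(benzyloxy)phenyl; "lower-unit aryl" = (2R,3R)-3,5,7-tris(benzyloxy)-2-[3,4,5-tris(benzyloxy)phenyl]chroman-8-yl.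

**Step 1**
Reactants: 1 (−)-epigallocatechin
Product: 2 hexa-O-benzyl-(−)-epigallocatechin
Conditions: BnBr (7 equiv), K2CO3, DMF, 0 °C → rt, argon; then NaH, Bu4NI (cat.), 0 °C → rt
Reagents that add atoms: benzyl bromide, BrCc1ccccc1
Why: Williamson etherification of the five phenoxides (K2CO3) and then of the secondary alkoxide (NaH) masks every acidic OH for the organolithium step, and no stereocenter is touched because C2 can no longer epimerise once the ring B phenols are alkylated.

**Step 2**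
Reactants: 2 hexa-O-benzyl-(−)-epigallocatechin
Product: 3 8-bromo-hexa-O-benzyl-(−)-epigallocatechin
Conditions: NBS (1.0 equiv), CH2Cl2, −78 °C → 0 °C
Reagents that add atoms: N-bromosuccinimide, O=C1CCC(=O)N1Br
Why: Electrophilic aromatic bromination goes to C8 of the phloroglucinol-type ring (ortho/para to three oxygens), the position NBS selects in 5,7-di-O-benzyl flavan-3-ols, and the stereocenters are untouched.

**Step 3**
Reactants: 4 1-[4-(benzyloxy)-2-hydroxyphenyl]ethan-1-one; 5 3,4,5-tris(benzyloxy)benzaldehyde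
Product: 6 (E)-1-[4-(benzyloxy)-2-hydroxyphenyl]-3-[3,4,5-tris(benzyloxy)phenyl]prop-2-en-1-one
Conditions: KOH (50% aq.), EtOH, rt, 48 h; then HCl (aq.)
Reagents that add atoms: none
Why: Claisen–Schmidt aldol condensation of a methyl ketone with a non-enolisable aldehyde gives the thermodynamic E-chalcone.

**Step 4**
Reactants: 6 (E)-2'-hydroxychalcone
Product: 7 5-(benzyloxy)-2-{(E)-3-[3,4,5-tris(benzyloxy)phenyl]prop-2-enoyl}phenyl tert-butyl carbonate
Conditions: Boc2O, DMAP (cat.), i-Pr2NEt, CH2Cl2, 0 °C → rt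
Reagents that add atoms: di-tert-butyl dicarbonate, CC(C)(C)OC(=O)OC(=O)OC(C)(C)C
Why: DMAP-catalysed O-acylation turns the chelated phenol into an aryl Boc carbonate that both removes the acidic proton and serves as the leaving-group relay for o-quinone methide formation.

**Step 5**
Reactants: 3 8-bromo-hexa-O-benzyl-(−)-epigallocatechin; 7 2'-O-Boc chalcone
Product: 12 (2S)-7-(benzyloxy)-2-(B-ring aryl)-4-(lower-unit aryl)-2H-chromene (B-ring aryl on the α face as in the target), via aryllithium 8 (not isolated), via lithium alkoxide 9 (not isolated), via lithium phenoxide carbonate 10 (not isolated), via o-quinone methide 11 (not isolated)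
Conditions: 3, t-BuLi (2.0 equiv), THF, −78 °C; then 7 (1.2 equiv), −78 °C → rt, 3 h; NH4Cl (aq.); chromatography
Reagents that add atoms: none
Why: Br/Li exchange gives 8, whose 1,2-addition to the enone carbonyl makes the C4–C8 interflavan bond; O-to-O Boc transfer and 1,4-elimination of tert-butyl carbonate then give the vinyl o-quinone methide 11, which closes ring C by thermal oxa-6π electrocyclisation, and because the remote lower-unit stereocenters give no useful bias at the new C2, 12 is isolated by chromatography from a roughly equal amount of its C2 epimer (a diastereomer, since the lower unit is enantiopure), which fixes the absolute configuration at C2.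

**Step 6**
Reactants: 12 (2S)-4-aryl-2H-chromene
Product: 14 deca-O-benzyl robinetinidol-(4α→8)-epigallocatechin (upper 3-OH free; upper unit 2R,3S,4S), via C3 alkylborane 13 (not isolated)
Conditions: BH3·THF, THF, 0 °C → rt; then NaOH (aq.), H2O2 (30%), 0 °C → rt
Reagents that add atoms: hydrogen peroxide, OO
Why: Hydroboration–oxidation adds H and B syn across C3=C4 from the face opposite the C2 aryl with boron on the less hindered C3, and oxidation with retention gives 3-OH trans to the C2 aryl and the C4 aryl trans to 3-OH, so C3 and C4 are set by C2.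

**Step 7**
Reactants: 14 deca-O-benzyl ether
Product: 15 robinetinidol-(4α→8)-epigallocatechin (target)
Conditions: H2 (1 atm), Pd(OH)2/C, THF/MeOH/H2O, rt; Sephadex LH-20
Reagents that add atoms: none
Why: Catalytic hydrogenolysis cleaves all ten benzyl ethers under neutral conditions that leave the interflavan C–C bond and the five stereocenters untouched.

**Compound list**
1 | (−)-epigallocatechin, (2R,3R)-2-(3,4,5-trihydroxyphenyl)chromane-3,5,7-triol | Oc1cc(O)c2c(c1)O[C@H](c1cc(O)c(O)c(O)c1)[C@H](O)C2 | starting material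
2 | hexa-O-benzyl-(−)-epigallocatechin, (2R,3R)-3,5,7-tris(benzyloxy)-2-[3,4,5-tris(benzyloxy)phenyl]chromane | O(Cc1ccccc1)c1cc(OCc2ccccc2)c2c(c1)O[C@H](c1cc(OCc3ccccc3)c(OCc3ccccc3)c(OCc3ccccc3)c1)[C@H](OCc1ccccc1)C2 | intermediate
3 | (2R,3R)-8-bromo-3,5,7-tris(benzyloxy)-2-[3,4,5-tris(benzyloxy)phenyl]chromane | O(Cc1ccccc1)c1cc(OCc2ccccc2)c2c(c1Br)O[C@H](c1cc(OCc3ccccc3)c(OCc3ccccc3)c(OCc3ccccc3)c1)[C@H](OCc1ccccc1)C2 | intermediate
4 | 1-[4-(benzyloxy)-2-hydroxyphenyl]ethan-1-one | CC(=O)c1ccc(OCc2ccccc2)cc1O | starting material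
5 | 3,4,5-tris(benzyloxy)benzaldehyde | O=Cc1cc(OCc2ccccc2)c(OCc2ccccc2)c(OCc2ccccc2)c1 | starting material
6 | (E)-1-[4-(benzyloxy)-2-hydroxyphenyl]-3-[3,4,5-tris(benzyloxy)phenyl]prop-2-en-1-one | O=C(/C=C/c1cc(OCc2ccccc2)c(OCc2ccccc2)c(OCc2ccccc2)c1)c1ccc(OCc2ccccc2)cc1O | intermediate
7 | 5-(benzyloxy)-2-{(E)-3-[3,4,5-tris(benzyloxy)phenyl]prop-2-enoyl}phenyl tert-butyl carbonate | O=C(/C=C/c1cc(OCc2ccccc2)c(OCc2ccccc2)c(OCc2ccccc2)c1)c1ccc(OCc2ccccc2)cc1OC(=O)OC(C)(C)C | intermediate
8 | 8-lithio derivative of 2 (C8–Li in place of the C8–Br of 3) | O(Cc1ccccc1)c1cc(OCc2ccccc2)c2c(c1[Li])O[C@H](c1cc(OCc3ccccc3)c(OCc3ccccc3)c(OCc3ccccc3)c1)[C@H](OCc1ccccc1)C2 | intermediate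
9 | lithium alkoxide from 1,2-addition of 8 to 7; the carbinol carbon bears O–Li, the lower-unit aryl, the 4-(benzyloxy)-2-(Boc-oxy)phenyl ring and the E-styryl arm (both carbinol epimers) | [Li]OC(/C=C/c1cc(OCc2ccccc2)c(OCc2ccccc2)c(OCc2ccccc2)c1)(c1ccc(OCc2ccccc2)cc1OC(=O)OC(C)(C)C)c1c(OCc2ccccc2)cc(OCc2ccccc2)c2c1O[C@H](c1cc(OCc3ccccc3)c(OCc3ccccc3)c(OCc3ccccc3)c1)[C@H](OCc1ccccc1)C2 | intermediate
10 | lithium phenoxide with the Boc group moved to the tertiary oxygen (tertiary tert-butyl carbonate) | CC(C)(C)OC(=O)OC(/C=C/c1cc(OCc2ccccc2)c(OCc2ccccc2)c(OCc2ccccc2)c1)(c1ccc(OCc2ccccc2)cc1O[Li])c1c(OCc2ccccc2)cc(OCc2ccccc2)c2c1O[C@H](c1cc(OCc3ccccc3)c(OCc3ccccc3)c(OCc3ccccc3)c1)[C@H](OCc1ccccc1)C2 | intermediate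
11 | o-quinone methide: 3-(benzyloxy)cyclohexa-2,4-dien-1-one whose C6 is doubly bonded to a carbon carrying the lower-unit aryl and the E-styryl arm, styryl arm on the carbonyl side | O=C1C=C(OCc2ccccc2)C=C/C1=C(/C=C/c1cc(OCc2ccccc2)c(OCc2ccccc2)c(OCc2ccccc2)c1)c1c(OCc2ccccc2)cc(OCc2ccccc2)c2c1O[C@H](c1cc(OCc3ccccc3)c(OCc3ccccc3)c(OCc3ccccc3)c1)[C@H](OCc1ccccc1)C2 | intermediate
12 | (2S)-7-(benzyloxy)-2-[3,4,5-tris(benzyloxy)phenyl]-4-(lower-unit aryl)-2H-chromene; same spatial sense at C2 as the target, descriptor S only because the CIP ranking changes next to the alkene | O(Cc1ccccc1)c1ccc2c(c1)O[C@H](c1cc(OCc3ccccc3)c(OCc3ccccc3)c(OCc3ccccc3)c1)C=C2c1c(OCc2ccccc2)cc(OCc2ccccc2)c2c1O[C@H](c1cc(OCc3ccccc3)c(OCc3ccccc3)c(OCc3ccccc3)c1)[C@H](OCc1ccccc1)C2 | intermediate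
13 | C3 alkylborane from 12: boron on C3 (β face), new hydrogen on C4 (β face), C2 and C4 aryl groups α | O(Cc1ccccc1)c1ccc2c(c1)O[C@H](c1cc(OCc3ccccc3)c(OCc3ccccc3)c(OCc3ccccc3)c1)[C@@H](B)[C@@H]2c1c(OCc2ccccc2)cc(OCc2ccccc2)c2c1O[C@H](c1cc(OCc3ccccc3)c(OCc3ccccc3)c(OCc3ccccc3)c1)[C@H](OCc1ccccc1)C2 | intermediate
14 | (2R,3S,4S)-7-(benzyloxy)-2-[3,4,5-tris(benzyloxy)phenyl]-4-(lower-unit aryl)chroman-3-ol (deca-O-benzyl target) | O(Cc1ccccc1)c1ccc2c(c1)O[C@H](c1cc(OCc3ccccc3)c(OCc3ccccc3)c(OCc3ccccc3)c1)[C@@H](O)[C@@H]2c1c(OCc2ccccc2)cc(OCc2ccccc2)c2c1O[C@H](c1cc(OCc3ccccc3)c(OCc3ccccc3)c(OCc3ccccc3)c1)[C@H](OCc1ccccc1)C2 | intermediate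
15 | robinetinidol-(4α→8)-epigallocatechin (CNP0275321.3) | Oc1ccc2c(c1)O[C@H](c1cc(O)c(O)c(O)c1)[C@@H](O)[C@@H]2c1c(O)cc(O)c2c1O[C@H](c1cc(O)c(O)c(O)c1)[C@H](O)C2 | target

**Totals and risks**
Total step count: 7. Longest linear sequence: 5 steps (1 → 2 → 3 → 12 → 14 → 15).

Step 5 is the most exposed step. The hindered aryllithium 8 may attack the Boc carbonyl or add 1,4, the Boc-transfer/elimination relay may stall, and ring closure shows no preference at C2, so at best about half of the material is 12. The fallback sets out from 6 and 3. Chalcone 6 is cyclised by oxa-Michael addition (NaOAc, EtOH, reflux) to the racemic flavanone F1. Aryllithium 8 (from 3 and t-BuLi), transmetallated with CeCl3 to suppress enolisation and ring opening, is added to the ketone of F1 to give the tertiary 4-aryl-flavan-4-ol F2 as a mixture of diastereomers. Acid dehydration (TsOH cat., toluene, rt) then gives the flav-3-ene as 12 together with its C2 epimer F3, which is removed by chromatography, and the route is rejoined at 12. F3 need not be lost: irradiation at 365 nm opens it to 11, which recloses to the 1:1 mixture for another separation.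

Step 6 may fail because the trisubstituted 1,1-diaryl alkene is crowded, so hydroboration may be slow or poorly face-selective. The fallback sets out from 12. Dimethyldioxirane (acetone, −20 °C) gives the acid-labile epoxide F4 on the face opposite the C2 aryl, and it is used crude. Hydrogenolysis over neutral-washed Raney nickel (Ni; H2 1 atm, THF/EtOAc, rt) then cleaves the doubly benzylic C4–O bond with retention. Nickel binds the oxirane oxygen on the open β face and delivers hydrogen to C4 from that same face, whereas palladium gives inversion. The 3-OH and 4-H therefore end up cis, as in hydroboration, and the route is rejoined at 14. Any benzyl ether lost on nickel does not matter, because step 7 removes them all.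

Step 7 may fail through incomplete removal of ten benzyl groups, hydrogenolytic opening of the benzylic C2–O1 bonds, or air oxidation of the two pyrogallol rings during isolation. The fallback sets out from 14. BCl3 with pentamethylbenzene as cation scavenger (CH2Cl2, −78 °C → −40 °C) removes the benzyl groups without hydrogen; the interflavan bond of a 5-deoxy upper unit tolerates this. The crude polyphenol is acetylated (Ac2O, pyridine) to the undecaacetate F5, which is stable and can be purified on silica. NaOMe (cat.) in degassed MeOH at 0 °C, followed by acidic ion-exchange resin, returns the route at 15.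

**Further compounds**
F1 | step 5 | rac-7-(benzyloxy)-2-[3,4,5-tris(benzyloxy)phenyl]chroman-4-one | O=C1CC(c2cc(OCc3ccccc3)c(OCc3ccccc3)c(OCc3ccccc3)c2)Oc2cc(OCc3ccccc3)ccc12
F2 | step 5 | 7-(benzyloxy)-2-[3,4,5-tris(benzyloxy)phenyl]-4-(lower-unit aryl)chroman-4-ol (epimers at C2 and C4) | OC1(CC(c2cc(OCc3ccccc3)c(OCc3ccccc3)c(OCc3ccccc3)c2)Oc2cc(OCc3ccccc3)ccc12)c1c(OCc2ccccc2)cc(OCc2ccccc2)c2c1O[C@H](c1cc(OCc3ccccc3)c(OCc3ccccc3)c(OCc3ccccc3)c1)[C@H](OCc1ccccc1)C2
F3 | step 5 | (2R)-7-(benzyloxy)-2-[3,4,5-tris(benzyloxy)phenyl]-4-(lower-unit aryl)-2H-chromene, the C2 epimer of 12 | O(Cc1ccccc1)c1ccc2c(c1)O[C@@H](c1cc(OCc3ccccc3)c(OCc3ccccc3)c(OCc3ccccc3)c1)C=C2c1c(OCc2ccccc2)cc(OCc2ccccc2)c2c1O[C@H](c1cc(OCc3ccccc3)c(OCc3ccccc3)c(OCc3ccccc3)c1)[C@H](OCc1ccccc1)C2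
F4 | step 6 | 3,4-epoxide of 12, oxygen on the β face (anti to the C2 aryl) | O(Cc1ccccc1)c1ccc2c(c1)O[C@H](c1cc(OCc3ccccc3)c(OCc3ccccc3)c(OCc3ccccc3)c1)[C@H]3O[C@@]23c1c(OCc2ccccc2)cc(OCc2ccccc2)c2c1O[C@H](c1cc(OCc3ccccc3)c(OCc3ccccc3)c(OCc3ccccc3)c1)[C@H](OCc1ccccc1)C2
F5 | step 7 | undeca-O-acetate of 15 | CC(=O)Oc1ccc2c(c1)O[C@H](c1cc(OC(C)=O)c(OC(C)=O)c(OC(C)=O)c1)[C@@H](OC(C)=O)[C@@H]2c1c(OC(C)=O)cc(OC(C)=O)c2c1O[C@H](c1cc(OC(C)=O)c(OC(C)=O)c(OC(C)=O)c1)[C@H](OC(C)=O)C2
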